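Percent of the starting complex charged is the unit of this note, and here is the bench you take over.

| setting | south | south-west | north | west | teal | green | ochre | amber |
|---|---|---|---|---|---|---|---|---|
| starting complex | 0.050 M | 0.025 M | 0.10 M | 0.050 M | 0.050 M (in portions, 5, over 5.0 min) | 0.050 M | 0.050 M | 0.050 M (fed, over 5.0 min) |
| incoming ligand | 0.0475 M | 0.0475 M | 0.0475 M | 0.024 M | 0.0475 M | 0.0475 M | 0.0475 M (fed, over 5.0 min) | 0.0475 M |
| remark | run made earlier | run made earlier | run made earlier | run made earlier | first portion at the start, last at 5.0 min | everything together at the start | all else is in the flask from the start; the feed brings no volume worth counting | all else is in the flask from the start; the feed brings no volume worth counting |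
| time |  |  |  |  | 25 min | 25 min | 25 min | 25 min |

- south (time / min: complex with one exchanged / %, complex with two exchanged / %): 3.00: 39.0, 4.2; 6.00: 41.9, 6.6; 10.0: 40.9, 8.2; 12.0: 39.7, 9.2; 15.0: 38.5, 9.8
- south-west (time / min: complex with one exchanged / %, complex with two exchanged / %): 6.00: 48.9, 9.4; 12.0: 48.2, 15.1; 20.0: 43.9, 18.1; 25.0: 41.7, 19.1; 30.0: 39.6, 20.0
- north (time / min: complex with one exchanged / %, complex with two exchanged / %): 2.50: 28.9, 1.9; 8.00: 29.4, 3.3; 15.0: 27.9, 4.6; 20.0: 26.7, 4.7; 30.0: 25.2, 4.5
- west (time / min: complex with one exchanged / %, complex with two exchanged / %): 6.00: 30.0, 2.7; 12.0: 30.1, 3.3; 20.0: 28.6, 4.5; 25.0: 27.5, 4.1; 30.0: 27.3, 3.6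

(readings scatter by 0.3 percentage points)



- the flask that comes out highest in share of complex with one exchanged in complex with one exchanged plus complex with two exchanged, or "all alike" when all lie within 1.5 percentage points (teal / green / ochre / amber / all alike)
- share of complex with one exchanged in complex with one exchanged plus complex with two exchanged at the end, teal
- share of complex with one exchanged in complex with one exchanged plus complex with two exchanged at the end, green
- share of complex with one exchanged in complex with one exchanged plus complex with two exchanged at the end, ochre
- share of complex with one exchanged in complex with one exchanged plus complex with two exchanged at the end, amber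

Each flask stays stirred until 25 min. The share asked for (the selectivity) is what you will read then, and I would follow it through the load, meaning [complex with one exchanged] + 2[complex with two exchanged] in the unit above. Two earlier runs were read at that same time:

west: load 35.7%, share 87.0%
south-west: load 79.9%, share 68.6%

The two runs differ in both charges, so the straight line through them is a rough ruler for 25 min: the share falls by 0.417 for each unit of load.

Next, how much ligand lands on complex? At the last reading, counting these two complexes, north, rich in complex, holds 72.0% of its ligand there, while south-west, with less complex, holds less, 41.9%. So I read ligand as going astray when little complex stands around it. I take north as the model for ochre, which feeds ligand into a flask full of complex, and south-west as the model for amber, whose ligand waits for its complex: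

ochre: load 68.4%, share 73.4%
amber: load 39.8%, share 85.3%

So I expect amber above ochre, with teal and green between them. Leave the order of addition alone: on this reckoning ochre carries more load than amber.

The forecast differs: all alike, with teal 79.6%, green 79.5%, ochre 79.4% and amber 79.7%, since “the flasks have forgotten how they were charged”.

The flasks give teal 82.4%, green 76.4%, ochre 73.8% and amber 84.2%, so amber comes out highest.

    starting complex + incoming ligand ⇌ leaving ligand + complex with one exchanged (K = 9.00, k = 10.0 M⁻¹ min⁻¹)
    complex with one exchanged + incoming ligand ⇌ leaving ligand + complex with two exchanged (K = 7.30, k = 3.70 M⁻¹ min⁻¹)
    complex with two exchanged + incoming ligand ⇌ leaving ligand + complex with three exchanged (K = 0.710, k = 38.0 M⁻¹ min⁻¹)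
    complex with one exchanged → over-reaction product (k = 0.00180 min⁻¹)
    incoming ligand → decomposed reagent (k = 0.0120 min⁻¹)
    2 incoming ligand → homo dimer (k = 4.00 M⁻¹ min⁻¹)

Of the gap of 10 percentage points between amber and ochre, the largest single effect is the path to homo dimer, acting together with the falling back of leaving ligand and complex with three exchanged: with the first struck out the gap is −0.28 points, with the second 1.6 points. At 25.0 min amber holds 0.0121 M of homo dimer, ochre 0.00502 M. At ochre's load of 63.0%, the ruler gives 75.6% against 73.8%. Ochre's neighbour charged with 0.12 M of incoming ligand carries a load of 98.8%, past the ruler's last reading, where the ruler gives 60.7% and the flask gives 51.6%.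

All runs were generated by integration with constants of no real substance, noise included.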